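The labdane is cut at C9–C11 and C10–C1. The route exploits the fact that C9 of ring B is the β-carbon and quaternary C10 the α-carbon of a 2-methylcyclohex-2-enone whose γ-carbon, C8 (the future exocyclic-methylene carbon), is masked as a ketal. In one telescoped operation a Cu(OTf)2–phosphoramidite catalyst adds the complete (13R,14S) side chain as a dialkylzinc to C9, and the regiodefined C10 enolate is captured by an α-silyl vinyl ketone. This fixes C9 and C10 and gives the 1,5-diketone from which ring A is closed. The precursors are the enone monoketal, an acetonide-protected dialkylzinc made by crotylboration, and 3-(trimethylsilyl)but-3-en-2-one.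

Key step: step 6

Numbering: atoms carry labdane numbers (C1–C10 decalin, C11–C15 side chain, C16 on C13, C17 exocyclic methylene, C18/C19 on C4, C20 on C10); α/β refer to the usual labdane drawing with C20 β.

Assumption: 1,4-dioxaspiro[4.5]dec-6-en-8-one and 3-(trimethylsilyl)but-3-en-2-one are treated as purchasable reagents. The vinyl ketone replaces plain but-3-en-2-one because lithium enolates polymerise the unsubstituted enone, and the carbon-bound silyl group is removed in the same step.

Step 1
Reactants: 1 1,4-dioxaspiro[4.5]dec-6-en-8-one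
Product: 2 7-iodo-1,4-dioxaspiro[4.5]dec-6-en-8-one
Conditions: I2, pyridine, CH2Cl2, 0 °C to rt
Reagents that add atoms: iodine, II
Why: Pyridine adds reversibly to the β-carbon, the resulting enolate is iodinated at the α-carbon and pyridine is expelled (addition–elimination α-iodination of an enone), while the dioxolane is inert to the non-acidic medium.

Step 2
Reactants: 2 7-iodo-1,4-dioxaspiro[4.5]dec-6-en-8-one
Product: 3 7-methyl-1,4-dioxaspiro[4.5]dec-6-en-8-one
Conditions: trimethylboroxine, PdCl2(dppf) (5 mol%), K2CO3, dioxane–H2O, 80 °C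
Reagents that add atoms: trimethylboroxine, CB1OB(C)OB(C)O1
Why: Suzuki–Miyaura coupling (oxidative addition of the alkenyl iodide to zerovalent palladium, methyl transfer from the boron ate complex, reductive elimination) places the future C20 methyl group on the α-carbon with no regiochemical ambiguity in the enone.

Step 3
Reactants: 4 2-[(tert-butyldimethylsilyl)oxy]acetaldehyde; 5 cis-but-2-ene
Product: 9 (2S,3R)-1-[(tert-butyldimethylsilyl)oxy]-3-methylpent-4-en-2-ol, via (Z)-but-2-enylpotassium 6 (not isolated), via (Z)-crotyldiisopinocampheylborane 7 (not isolated), via borinate adduct 8 (not isolated)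
Conditions: 5, n-BuLi, KOt-Bu, THF, −78 to −45 °C; (−)-Ipc2BOMe [from (+)-α-pinene], −78 °C; BF3·OEt2; 4, −78 °C; NaOH, H2O2, 0 °C to rt
Reagents that add atoms: none
Why: Brown asymmetric crotylboration proceeds through a closed chair (Zimmerman–Traxler) transition state, so the Z geometry gives the syn C13-methyl/C14-hydroxyl relationship and the isopinocampheyl groups derived from (+)-α-pinene direct attack to the Si face of the aldehyde, setting 2S (C14) and 3R (C13).

Step 4
Reactants: 9 (2S,3R)-1-[(tert-butyldimethylsilyl)oxy]-3-methylpent-4-en-2-ol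
Product: 11 (4S)-4-[(2R)-but-3-en-2-yl]-2,2-dimethyl-1,3-dioxolane, via free 1,2-diol 10 (not isolated)
Conditions: p-TsOH·H2O (cat.), MeOH, rt; then excess 2,2-dimethoxypropane, acetone, rt; Et3N quench
Reagents that add atoms: 2,2-dimethoxypropane, COC(C)(C)OC
Why: Acid-catalysed methanolysis cleaves the primary silyl ether and transketalisation closes the five-membered acetonide, a protecting-group exchange that leaves both stereocentres untouched and gives a diol mask stable to organometallics, strong base and hydrazine.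

Step 5
Reactants: 11 (4S)-4-[(2R)-but-3-en-2-yl]-2,2-dimethyl-1,3-dioxolane (two molecules per molecule of 13)
Product: 13 bis{(3R)-3-[(4S)-2,2-dimethyl-1,3-dioxolan-4-yl]butyl}zinc, via alkyldiethylborane 12 (not isolated)
Conditions: 11 (2.0 equiv), Et2BH (2.0 equiv, from BH3·SMe2 and Et3B), Et2O, 0 °C to rt; Et2Zn (neat, excess), 0 °C; Et3B and excess Et2Zn removed at 0.1 mmHg, 40 °C; used as PhMe solution
Reagents that add atoms: diethylzinc, CC[Zn]CC; (4S)-4-[(2R)-but-3-en-2-yl]-2,2-dimethyl-1,3-dioxolane (second molecule of 11), C=C[C@@H](C)[C@H]1COC(C)(C)O1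
Why: Anti-Markovnikov hydroboration places boron on the terminal carbon (C11) of each of the two molecules of 11, and boron–zinc exchange with Et2Zn, driven by evaporation of Et3B and of the surplus Et2Zn, gathers the two primary alkyl groups on one zinc atom as the salt-free dialkylzinc without touching C13 and C14.

Step 6
Reactants: 3 7-methyl-1,4-dioxaspiro[4.5]dec-6-en-8-one; 13 bis{(3R)-3-[(4S)-2,2-dimethyl-1,3-dioxolan-4-yl]butyl}zinc; 14 3-(trimethylsilyl)but-3-en-2-one
Product: 19 (6R,7R)-7-methyl-7-(3-oxobutyl)-6-{(3R)-3-[(4S)-2,2-dimethyl-1,3-dioxolan-4-yl]butyl}-1,4-dioxaspiro[4.5]decan-8-one, via alkylzinc enolate 15 (not isolated), via trimethylsilyl enol ether 16 (not isolated), via lithium enolate 17 (not isolated), via C-silylated diketone 18 (not isolated)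
Conditions: Cu(OTf)2 (3 mol%), (S,R,R)-L (6 mol%) [L = (S)-binaphthol phosphoramidite of bis[(R)-1-phenylethyl]amine], 13 (1.3 equiv), PhMe, −30 °C; TMSOTf, Et3N, −30 to 0 °C; volatiles off, pentane extraction and filtration under Ar, THF; MeLi, 0 °C to rt; 14, −78 to −20 °C; AcOH then TBAF, 0 °C
Reagents that add atoms: none
Why: Monovalent copper (formed from Cu(OTf)2 and the zinc reagent) bound to the phosphoramidite transfers one alkyl group of 13 to the β-carbon C9 of 3 through a π-complex and σ-alkylcopper intermediate, leaving the regiodefined enolate 15; O-silylation to 16, Si–O cleavage by MeLi to 17 and Michael addition to the α-silyl enone 14 then form C10–C1, and buffered fluoride removes the carbon-bound silyl group of 18. The closest known reaction types are the copper/phosphoramidite-catalysed conjugate addition of dialkylzincs to cyclohexenones with silyl trapping of the zinc enolate, and the conjugate addition–annulation of 2-methylcyclohexenone in which the enolate is captured by an α-silyl vinyl ketone. No ring is closed in this step; ring A is closed in step 7. C9 is set by the catalyst: the (S,R,R) ligand is expected to deliver the alkyl group to the Re face of C9 of 3 (spatially the face whose attack on cyclohex-2-enone gives (S)-3-ethylcyclohexanone), overriding the remote C13/C14 centres, and the antipodal ligand is the remedy should the sense prove opposite. C10 is set by the substrate: the enolate is attacked axially on the face anti to the pseudoaxial C9 chain, so C1 ends trans and the C10 methyl cis to C11. The step needs 1,4-selectivity and a fixed enolate regiochemistry, secured by the C8 ketal (no enolisable position on that side and inductive activation of the sluggish α-methyl enone), by the aprotic silyl/lithium relay that prevents equilibration to the C6 enolate, and by the silyl group of 14, which suppresses polymerisation and proton transfer.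

Step 7
Reactants: 19 (6R,7R)-7-methyl-7-(3-oxobutyl)-6-{(3R)-3-[(4S)-2,2-dimethyl-1,3-dioxolan-4-yl]butyl}-1,4-dioxaspiro[4.5]decan-8-one
Product: 21 (4aR,5R)-5-{(3R)-3-[(4S)-2,2-dimethyl-1,3-dioxolan-4-yl]butyl}-6,6-(ethylenedioxy)-4a-methyl-4,4a,5,6,7,8-hexahydronaphthalen-2(3H)-one, via ketol 20 (not isolated)
Conditions: KOH, MeOH, 65 °C
Reagents that add atoms: none
Why: Intramolecular aldol condensation (second stage of a Robinson annulation): the methyl ketone enolate at C4 adds to the C5 ketone in a 6-(enolendo)-exo-trig closure and the ketol dehydrates to the conjugated 4-en-3-one, while C9 and C10 carry no acidic hydrogen and cannot epimerise.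

Step 8
Reactants: 21 (4aR,5R)-5-{(3R)-3-[(4S)-2,2-dimethyl-1,3-dioxolan-4-yl]butyl}-6,6-(ethylenedioxy)-4a-methyl-4,4a,5,6,7,8-hexahydronaphthalen-2(3H)-one
Product: 23 (4aR,5R)-5-{(3R)-3-[(4S)-2,2-dimethyl-1,3-dioxolan-4-yl]butyl}-6,6-(ethylenedioxy)-1,1,4a-trimethyl-3,4,4a,5,6,7-hexahydronaphthalen-2(1H)-one, via monomethyl ketone 22 (not isolated)
Conditions: KOt-Bu (3.5 equiv), t-BuOH–THF, rt; MeI (excess), rt
Reagents that add atoms: iodomethane, CI
Why: Deconjugative α,α-dialkylation: the extended dienolate (O–C3 to C6) is methylated twice at C4 because α-alkylation is kinetically preferred, which creates the C4 gem-dimethyl group and moves the alkene to C5=C6, a standard operation on octalone and steroid 4-en-3-ones.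

Step 9
Reactants: 23 (4aR,5R)-5-{(3R)-3-[(4S)-2,2-dimethyl-1,3-dioxolan-4-yl]butyl}-6,6-(ethylenedioxy)-1,1,4a-trimethyl-3,4,4a,5,6,7-hexahydronaphthalen-2(1H)-one
Product: 25 (1R,8aR)-1-{(3R)-3-[(4S)-2,2-dimethyl-1,3-dioxolan-4-yl]butyl}-2,2-(ethylenedioxy)-5,5,8a-trimethyl-1,2,3,5,6,7,8,8a-octahydronaphthalene, via hydrazone 24 (not isolated)
Conditions: N2H4·H2O, KOH, diethylene glycol, 130 °C then 200 °C
Reagents that add atoms: none
Why: Wolff–Kishner reduction (Huang-Minlon procedure): the hydrazone of the hindered C3 ketone loses N2 under hot KOH to leave a methylene group, conditions to which the ketal, the acetonide and the isolated C5=C6 alkene are inert.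

Step 10
Reactants: 25 (1R,8aR)-1-{(3R)-3-[(4S)-2,2-dimethyl-1,3-dioxolan-4-yl]butyl}-2,2-(ethylenedioxy)-5,5,8a-trimethyl-1,2,3,5,6,7,8,8a-octahydronaphthalene
Product: 26 (1R,4aS,8aS)-1-{(3R)-3-[(4S)-2,2-dimethyl-1,3-dioxolan-4-yl]butyl}-2,2-(ethylenedioxy)-5,5,8a-trimethyldecahydronaphthalene
Conditions: H2 (4 atm), 10% Pd/C, EtOAc, rt
Reagents that add atoms: none
Why: Heterogeneous hydrogenation should deliver hydrogen to the α face of C5=C6, opposite the axial C10 methyl, the 4β-methyl and the β-oriented C9 chain, setting 5α-H (5S) and the trans-decalin in a neutral medium that spares both ketals.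

Step 11
Reactants: 26 (1R,4aS,8aS)-1-{(3R)-3-[(4S)-2,2-dimethyl-1,3-dioxolan-4-yl]butyl}-2,2-(ethylenedioxy)-5,5,8a-trimethyldecahydronaphthalene
Product: 27 (1R,4aS,8aS)-1-[(3R,4S)-4,5-dihydroxy-3-methylpentyl]-5,5,8a-trimethyloctahydronaphthalen-2(1H)-one
Conditions: 2 M HCl, THF, 40 °C
Reagents that add atoms: water, O
Why: Aqueous acid hydrolyses the dioxolane and the acetonide in one operation (acetal hydrolysis), and C9, now α to the C8 ketone, already holds its side chain equatorial (the thermodynamically preferred arrangement), so enolisation cannot erode it.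

Step 12
Reactants: 27 (1R,4aS,8aS)-1-[(3R,4S)-4,5-dihydroxy-3-methylpentyl]-5,5,8a-trimethyloctahydronaphthalen-2(1H)-one
Product: 28 (2S,3R)-3-methyl-5-[(1S,4aS,8aS)-5,5,8a-trimethyl-2-methylidenedecahydronaphthalen-1-yl]pentane-1,2-diol
Conditions: Ph3PCH3Br (6 equiv), KOt-Bu (5.5 equiv), PhMe, 0 to 90 °C
Reagents that add atoms: methyltriphenylphosphonium bromide, C[P+](c1ccccc1)(c1ccccc1)c1ccccc1.[Br-]
Why: Wittig methylenation of the C8 ketone with excess non-stabilised ylide (the surplus absorbs the two hydroxyl protons) gives the exocyclic C8=C17 alkene, a standard transformation of 8-oxo-17-norlabdanes in which C9 stays in its favoured equatorial configuration.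

Step 13
Reactants: 28 (2S,3R)-3-methyl-5-[(1S,4aS,8aS)-5,5,8a-trimethyl-2-methylidenedecahydronaphthalen-1-yl]pentane-1,2-diol
Product: 29 (2S,3R)-2-hydroxy-3-methyl-5-[(1S,4aS,8aS)-5,5,8a-trimethyl-2-methylidenedecahydronaphthalen-1-yl]pentyl acetate
Conditions: AcCl (1.05 equiv), 2,4,6-collidine, CH2Cl2, −78 °C
Reagents that add atoms: acetyl chloride, CC(Cl)=O
Why: Kinetic acylation with AcCl and a hindered pyridine base at low temperature is selective for the unhindered primary C15 hydroxyl over the secondary C14 hydroxyl next to the C13 methyl branch, giving the target monoacetate.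

Compound list
1 | 1,4-dioxaspiro[4.5]dec-6-en-8-one | O=C1CCC2(OCCO2)C=C1 | starting material
2 | 7-iodo-1,4-dioxaspiro[4.5]dec-6-en-8-one | O=C1CCC2(OCCO2)C=C1I | intermediate
3 | 7-methyl-1,4-dioxaspiro[4.5]dec-6-en-8-one | CC1=CC2(CCC1=O)OCCO2 | intermediate
4 | 2-[(tert-butyldimethylsilyl)oxy]acetaldehyde | CC(C)(C)[Si](C)(C)OCC=O | starting material
5 | cis-but-2-ene | C/C=C\C | starting material
6 | (Z)-but-2-enylpotassium | C/C=C\C[K] | intermediate
7 | (Z)-but-2-enylbis(isopinocampheyl)borane, isopinocampheyl groups from (+)-α-pinene | C/C=C\CB([C@@H]1C[C@@H]2C[C@H]([C@H]1C)C2(C)C)[C@@H]1C[C@@H]2C[C@H]([C@H]1C)C2(C)C | intermediate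
8 | (2S,3R)-1-[(tert-butyldimethylsilyl)oxy]-3-methylpent-4-en-2-yl bis(isopinocampheyl)borinate | C=C[C@@H](C)[C@H](OB([C@@H]1C[C@@H]2C[C@H]([C@H]1C)C2(C)C)[C@@H]1C[C@@H]2C[C@H]([C@H]1C)C2(C)C)CO[Si](C)(C)C(C)(C)C | intermediate
9 | (2S,3R)-1-[(tert-butyldimethylsilyl)oxy]-3-methylpent-4-en-2-ol | C=C[C@@H](C)[C@H](O)CO[Si](C)(C)C(C)(C)C | intermediate
10 | (2S,3R)-3-methylpent-4-ene-1,2-diol | C=C[C@@H](C)[C@H](O)CO | intermediate
11 | (4S)-4-[(2R)-but-3-en-2-yl]-2,2-dimethyl-1,3-dioxolane | C=C[C@@H](C)[C@H]1COC(C)(C)O1 | intermediate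
12 | diethyl{(3R)-3-[(4S)-2,2-dimethyl-1,3-dioxolan-4-yl]butyl}borane | CCB(CC)CC[C@@H](C)[C@H]1COC(C)(C)O1 | intermediate
13 | bis{(3R)-3-[(4S)-2,2-dimethyl-1,3-dioxolan-4-yl]butyl}zinc | [Zn](CC[C@@H](C)[C@H]1COC(C)(C)O1)CC[C@@H](C)[C@H]1COC(C)(C)O1 | intermediate
14 | 3-(trimethylsilyl)but-3-en-2-one | CC(=O)C(=C)[Si](C)(C)C | starting material
15 | alkylzinc enolate of the conjugate adduct (zinc on the C5 oxygen, second side-chain alkyl still on zinc; 9-H α) | CC1=C(O[Zn]CC[C@@H](C)[C@H]2COC(C)(C)O2)CCC3(OCCO3)[C@@H]1CC[C@@H](C)[C@H]4COC(C)(C)O4 | intermediate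
16 | (6R)-6-{(3R)-3-[(4S)-2,2-dimethyl-1,3-dioxolan-4-yl]butyl}-7-methyl-8-[(trimethylsilyl)oxy]-1,4-dioxaspiro[4.5]dec-7-ene | CC1=C(O[Si](C)(C)C)CCC2(OCCO2)[C@@H]1CC[C@@H](C)[C@H]3COC(C)(C)O3 | intermediate
17 | lithium enolate corresponding to 16 (lithium on the C5 oxygen) | CC1=C(O[Li])CCC2(OCCO2)[C@@H]1CC[C@@H](C)[C@H]3COC(C)(C)O3 | intermediate
18 | (6R,7R)-7-methyl-7-[3-oxo-2-(trimethylsilyl)butyl]-6-{(3R)-3-[(4S)-2,2-dimethyl-1,3-dioxolan-4-yl]butyl}-1,4-dioxaspiro[4.5]decan-8-one (both epimers at the silyl-bearing carbon) | CC(=O)C(C[C@@]1(C)C(=O)CCC2(OCCO2)[C@@H]1CC[C@@H](C)[C@H]3COC(C)(C)O3)[Si](C)(C)C | intermediate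
19 | (6R,7R)-7-methyl-7-(3-oxobutyl)-6-{(3R)-3-[(4S)-2,2-dimethyl-1,3-dioxolan-4-yl]butyl}-1,4-dioxaspiro[4.5]decan-8-one | CC(=O)CC[C@@]1(C)C(=O)CCC2(OCCO2)[C@@H]1CC[C@@H](C)[C@H]3COC(C)(C)O3 | intermediate
20 | ketol from closure of ring A (5-hydroxy-3-ketone, either C5 epimer; C8 ketal, 10β-methyl, 9α-H) | O=C1CC[C@@]2(C)C(O)(C1)CCC3(OCCO3)[C@@H]2CC[C@@H](C)[C@H]4COC(C)(C)O4 | intermediate
21 | (4aR,5R)-5-{(3R)-3-[(4S)-2,2-dimethyl-1,3-dioxolan-4-yl]butyl}-6,6-(ethylenedioxy)-4a-methyl-4,4a,5,6,7,8-hexahydronaphthalen-2(3H)-one (4-en-3-one) | O=C1CC[C@@]2(C)C(=C1)CCC3(OCCO3)[C@@H]2CC[C@@H](C)[C@H]4COC(C)(C)O4 | intermediate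
22 | 4-methyl-5-en-3-one (mono-methylated ketone, either C4 epimer) | CC1C(=O)CC[C@@]2(C)C1=CCC3(OCCO3)[C@@H]2CC[C@@H](C)[C@H]4COC(C)(C)O4 | intermediate
23 | (4aR,5R)-5-{(3R)-3-[(4S)-2,2-dimethyl-1,3-dioxolan-4-yl]butyl}-6,6-(ethylenedioxy)-1,1,4a-trimethyl-3,4,4a,5,6,7-hexahydronaphthalen-2(1H)-one (4,4-dimethyl-5-en-3-one) | CC1(C)C(=O)CC[C@@]2(C)C1=CCC3(OCCO3)[C@@H]2CC[C@@H](C)[C@H]4COC(C)(C)O4 | intermediate
24 | hydrazone of 23 at C3 | CC1(C)C(=NN)CC[C@@]2(C)C1=CCC3(OCCO3)[C@@H]2CC[C@@H](C)[C@H]4COC(C)(C)O4 | intermediate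
25 | (1R,8aR)-1-{(3R)-3-[(4S)-2,2-dimethyl-1,3-dioxolan-4-yl]butyl}-2,2-(ethylenedioxy)-5,5,8a-trimethyl-1,2,3,5,6,7,8,8a-octahydronaphthalene | CC1(C)CCC[C@@]2(C)C1=CCC3(OCCO3)[C@@H]2CC[C@@H](C)[C@H]4COC(C)(C)O4 | intermediate
26 | (1R,4aS,8aS)-1-{(3R)-3-[(4S)-2,2-dimethyl-1,3-dioxolan-4-yl]butyl}-2,2-(ethylenedioxy)-5,5,8a-trimethyldecahydronaphthalene | CC1(C)CCC[C@@]2(C)[C@H]1CCC3(OCCO3)[C@@H]2CC[C@@H](C)[C@H]4COC(C)(C)O4 | intermediate
27 | (1R,4aS,8aS)-1-[(3R,4S)-4,5-dihydroxy-3-methylpentyl]-5,5,8a-trimethyloctahydronaphthalen-2(1H)-one | CC1(C)CCC[C@@]2(C)[C@H]1CCC(=O)[C@@H]2CC[C@@H](C)[C@H](O)CO | intermediate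
28 | (2S,3R)-3-methyl-5-[(1S,4aS,8aS)-5,5,8a-trimethyl-2-methylidenedecahydronaphthalen-1-yl]pentane-1,2-diol | C=C1CC[C@H]2C(C)(C)CCC[C@]2(C)[C@H]1CC[C@@H](C)[C@H](O)CO | intermediate
29 | (2S,3R)-2-hydroxy-3-methyl-5-[(1S,4aS,8aS)-5,5,8a-trimethyl-2-methylidenedecahydronaphthalen-1-yl]pentyl acetate (CNP0282247.2) | C=C1CC[C@H]2C(C)(C)CCC[C@]2(C)[C@H]1CC[C@@H](C)[C@H](O)COC(C)=O | target

Total step count: 13. Longest linear sequence: 11 steps (steps 3–13, from 4 and 5).

Steps most likely to fail

Step 6. The alkyl transfer to the α-methylated, γ,γ-dioxygenated enone may be slow or poorly face-selective, the silyl triflate may ionise the ketal during trapping, or the congested C10 enolate may undergo proton transfer instead of Michael addition. The fallback sets out from 3 and 13: the same Cu(OTf)2/phosphoramidite conjugate addition is simply quenched with aqueous NH4Cl to give the 2,3-trans ketone (6R,7R)-7-methyl-6-{(3R)-3-[(4S)-2,2-dimethyl-1,3-dioxolan-4-yl]butyl}-1,4-dioxaspiro[4.5]decan-8-one F1. Ring A is then built by a classical base-mediated Robinson annulation under thermodynamic control (but-3-en-2-one, catalytic KOH in MeOH at 0 °C, then NaOMe in MeOH at reflux). The more substituted C10 enolate should add to the enone anti to the C9 chain, and the adduct cyclises and dehydrates, so the sequence rejoins the route at 21.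

Step 10. Hydrogen uptake at the hindered trisubstituted C5=C6 alkene next to the C4 gem-dimethyl group may stall, and forcing conditions may erode α-face delivery or isomerise the alkene. The fallback sets out from 25 and uses a radical hydrogen-atom-transfer hydrogenation (Mn(dpm)3, PhSiH3, t-BuOOH, i-PrOH, rt). The tertiary C5 radical is reduced under thermodynamic control, which favours the trans ring fusion; no new compound is involved and the route is rejoined at 26.

Step 12. The ylide may act as a base toward the hindered, enolisable C8 ketone, or the dialkoxide may precipitate and stop the conversion. The fallback sets out from 27 and is a Peterson olefination. Me3SiCH2Li premixed with CeCl3 (THF, −78 °C, extra equivalents for the diol) should add to the ketone to give the β-hydroxysilane 8-hydroxy-8-[(trimethylsilyl)methyl]-17-norlabdane-14,15-diol F2 (either C8 epimer). KH in THF then induces syn elimination of silanolate and returns the route at 28.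

Further compounds
F1 | step 6 | (6R,7R)-7-methyl-6-{(3R)-3-[(4S)-2,2-dimethyl-1,3-dioxolan-4-yl]butyl}-1,4-dioxaspiro[4.5]decan-8-one | C[C@H]1C(=O)CCC2(OCCO2)[C@@H]1CC[C@@H](C)[C@H]3COC(C)(C)O3
F0 | step 10 | none | none
F2 | step 12 | (13R,14S)-8-hydroxy-8-[(trimethylsilyl)methyl]-17-norlabdane-14,15-diol (either C8 epimer) | C[Si](C)(C)CC1(O)CC[C@H]2C(C)(C)CCC[C@]2(C)[C@H]1CC[C@@H](C)[C@H](O)CO
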